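The enone carbonyl carbon of this chalcone sits between C1' of ring A and Cα of the styryl arm. It is therefore treated as carbon monoxide, and both of its carbon–carbon bonds are cut at once. A palladium-catalysed carbonylative Heck reaction joins a ring A aryl iodide, CO and a ring B styrene in one operation. The iodine position fixes the acylation site, and the reaction delivers the E Cα=Cβ bond. The precursor is 4-iodoresorcinol carrying the geranyl ether on the oxygen para to iodine and a tert-butyldimethylsilyl ether on the ortho oxygen. Its partner is 4-silyloxystyrene. One buffered fluoride step then frees both phenols under near-neutral conditions that spare the geranyl ether.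

Key step: step 3

Remark: the target is read as the 4'-O-geranyl ether of isoliquiritigenin. Ring A carries 2'-OH ortho and geranyloxy para to the carbonyl, ring B carries 4-OH, and both the geranyl C2=C3 and the Cα=Cβ bonds are E. Geranyl = (2E)-3,7-dimethylocta-2,6-dien-1-yl and TBS = tert-butyldimethylsilyl. 4-(TBS-oxy)styrene is taken to be a catalogue monomer.

Step 1
Reactants: 1 4-iodobenzene-1,3-diol (4-iodoresorcinol); 2 geranyl bromide
Product: 3 5-(geranyloxy)-2-iodophenol
Conditions: 1 (1.5 equiv), 2 (1.0 equiv, slow addition), K2CO3 (1.2 equiv), acetone, 0 °C to rt, N2; SiO2 chromatography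
Reagents that add atoms: none
Why: Williamson ether synthesis (SN2 at the primary allylic carbon, so the E alkene is retained), in which the oxygen flanked by iodine is sterically shielded and its phenoxide is inductively stabilised and less nucleophilic, so the remote oxygen should react preferentially, while keeping 2 as the limiting reagent curbs dialkylation and lets the minor regioisomer, any diether and surplus 1 be removed on silica.

Step 2
Reactants: 3 5-(geranyloxy)-2-iodophenol
Product: 4 tert-butyl[5-(geranyloxy)-2-iodophenoxy]dimethylsilane
Conditions: TBSCl (1.3 equiv), imidazole (2.5 equiv), DMF, rt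
Reagents that add atoms: tert-butyldimethylsilyl chloride (TBSCl), CC(C)(C)[Si](C)(C)Cl
Why: Imidazole-promoted O-silylation of a phenol is an acid-free protocol that leaves the carbon–iodine bond, the allylic ether and both trisubstituted alkenes untouched and masks the one acidic OH that could otherwise intercept an aroylpalladium species.

Step 3
Reactants: 4 tert-butyl[5-(geranyloxy)-2-iodophenoxy]dimethylsilane; 5 carbon monoxide; 6 tert-butyldimethyl(4-vinylphenoxy)silane
Product: 7 (2E)-1-[2-(TBS-oxy)-4-(geranyloxy)phenyl]-3-[4-(TBS-oxy)phenyl]prop-2-en-1-one (2',4-bis-O-TBS ether of the target)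
Conditions: Pd(OAc)2 (2 mol %), n-BuP(1-Ad)2 (6 mol %), NEt3 (3 equiv), 6 (2 equiv), CO (10 bar), dry 1,4-dioxane, 100 °C, autoclave
Reagents that add atoms: none
Why: Zerovalent palladium formed from Pd(OAc)2, the phosphine and NEt3 inserts into the carbon–iodine bond of 4, the electron-rich and ortho-crowded aryl group migrates quickly onto coordinated CO, and the resulting aroyl complex of divalent palladium adds syn across the vinyl group of 6 so that the acyl carbon bonds to the CH2 terminus and the metal ends on the benzylic carbon. Bond rotation and syn β-hydride elimination of one of the two Cα hydrogens then release the enone, the E geometry following from the conformer that keeps the aroyl and aryl groups apart, and NEt3 takes up hydrogen iodide to return zerovalent palladium. This is a carbonylative Heck (carbonylative vinylation) reaction, a known way of turning aryl iodides, CO and styrenes into chalcones. No ring is closed and no stereocentre is created, the only stereochemical outcome being the E Cα=Cβ bond, while the E geranyl alkene is a spectator. Uptake of CO ahead of plain Heck arylation rests on the CO pressure and the bulky donor phosphine, the acylation site on ring A is dictated by where iodine sits, and both phenols are silylated so that no free ArOH can capture the aroylpalladium as an aryl ester. Ionisation of the geranyl aryl ether is held back because oxidative addition to the aryl iodide is far faster than to a trisubstituted allyl ether, CO-ligated palladium is a poor nucleophile, and NEt3 cannot carry off an allyl complex.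

Step 4
Reactants: 7 2',4-bis-O-TBS ether of the target
Product: 8 (2E)-1-[4-(geranyloxy)-2-hydroxyphenyl]-3-(4-hydroxyphenyl)prop-2-en-1-one (target)
Conditions: Bu4NF (2.5 equiv), AcOH (3 equiv), THF, 0 °C
Reagents that add atoms: none
Why: Fluoride-induced cleavage of aryl silyl ethers, driven by the strong Si–F bond and the good phenoxide leaving groups, should be fast at 0 °C at both sites, and the acetic acid buffer protonates each phenoxide at once so that the 2'-oxygen does not add to Cβ (flavanone closure) and the geranyl ether never meets strong acid.

Compound list
1 | 4-iodobenzene-1,3-diol (4-iodoresorcinol) | Oc1ccc(I)c(O)c1 | starting material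
2 | geranyl bromide, (2E)-1-bromo-3,7-dimethylocta-2,6-diene | CC(C)=CCC/C(C)=C/CBr | starting material
3 | 5-(geranyloxy)-2-iodophenol | CC(C)=CCC/C(C)=C/COc1ccc(I)c(O)c1 | intermediate
4 | tert-butyl[5-(geranyloxy)-2-iodophenoxy]dimethylsilane | CC(C)=CCC/C(C)=C/COc1ccc(I)c(O[Si](C)(C)C(C)(C)C)c1 | intermediate
5 | carbon monoxide | [C-]#[O+] | starting material
6 | tert-butyldimethyl(4-vinylphenoxy)silane | C=Cc1ccc(O[Si](C)(C)C(C)(C)C)cc1 | starting material
7 | (2E)-1-[2-(TBS-oxy)-4-(geranyloxy)phenyl]-3-[4-(TBS-oxy)phenyl]prop-2-en-1-one | CC(C)=CCC/C(C)=C/COc1ccc(C(=O)/C=C/c2ccc(O[Si](C)(C)C(C)(C)C)cc2)c(O[Si](C)(C)C(C)(C)C)c1 | intermediate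
8 | (2E)-1-[4-(geranyloxy)-2-hydroxyphenyl]-3-(4-hydroxyphenyl)prop-2-en-1-one | CC(C)=CCC/C(C)=C/COc1ccc(C(=O)/C=C/c2ccc(O)cc2)c(O)c1 | target

Total step count: 4
Longest linear sequence: 4 steps (1 to 3 to 4 to 7 to 8)

Steps most likely to fail

Step 3. Several things may go wrong:
- Direct arylation of the styrene may outrun CO insertion.
- Palladium may ionise the geranyl ether, with loss or allylic transposition of the geranyl group. This matters most once the ether oxygen has become para to a ketone.
- The styrene may polymerise thermally.
- The labile 2'-silyl group may be shed at 100 °C.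

The fallback replaces the carbonylation by a polar acylation. It sets out from 4 and rejoins the route at 7.
- The ring B arm comes from a Horner–Wadsworth–Emmons olefination of commercial 4-(TBS-oxy)benzaldehyde with commercial diethyl [2-(methoxy(methyl)amino)-2-oxoethyl]phosphonate (NaH, THF, 0 °C). This should give the Weinreb amide (2E)-3-[4-(TBS-oxy)phenyl]-N-methoxy-N-methylprop-2-enamide F1.
- Iodide 4 undergoes iodine–magnesium exchange with i-PrMgCl·LiCl in THF at −20 to 0 °C to give [2-(TBS-oxy)-4-(geranyloxy)phenyl]magnesium chloride F2. Magnesium is chosen over lithium so that oxygen-to-carbon silyl migration stays slow.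
- Addition of F2 to F1 forms a chelated tetrahedral adduct that collapses only on NH4Cl work-up, which should deliver enone 7 without over-addition.

Step 1. Discrimination between the two phenolic oxygens may be poor, and over-alkylation and some C-alkylation of the electron-rich ring may also occur. The fallback fixes the regiochemistry with a bulky temporary acyl group before any geranyl unit is spent. It sets out from 1 and rejoins the route at 4.
- Pivaloyl chloride (1 equiv) and pyridine in CH2Cl2 at −20 °C should acylate the unhindered oxygen to give 3-hydroxy-4-iodophenyl pivalate F3.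
- TBSCl and imidazole in DMF convert F3 into 3-(TBS-oxy)-4-iodophenyl pivalate F4.
- i-Bu2AlH in CH2Cl2 at −78 °C removes the ester reductively to give 3-(TBS-oxy)-4-iodophenol F5, without touching the silyl ether or the iodide.
- A Mitsunobu etherification of F5 with geraniol (PPh3, DIAD, THF, 0 °C) then leads to 4. It is base-free, so it avoids silyl scrambling between phenoxides.

Step 4. Basic fluoride or transient phenoxide may trigger oxa-Michael ring closure of the freed 2'-oxygen onto the enone, or may erode material by retro-aldol cleavage. The fallback changes the protecting-group class from silyl ethers to esters. It sets out from 3 and rejoins the route at 8.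
- Ac2O and pyridine give 5-(geranyloxy)-2-iodophenyl acetate F6.
- The carbonylative Heck conditions of step 3, applied to F6 with commercial 4-acetoxystyrene, should give the 2',4-di-O-acetyl derivative of the target F7.
- Methanolysis with K2CO3 (0.2 equiv) in MeOH at 0 °C to rt, followed by an NH4Cl quench, releases 8. This medium is far milder than the strong alkali in which 2'-hydroxychalcones are routinely prepared and persist.

Further compounds
F1 | step 3 | (2E)-3-[4-(TBS-oxy)phenyl]-N-methoxy-N-methylprop-2-enamide | CON(C)C(=O)/C=C/c1ccc(O[Si](C)(C)C(C)(C)C)cc1
F2 | step 3 | [2-(TBS-oxy)-4-(geranyloxy)phenyl]magnesium chloride | CC(C)=CCC/C(C)=C/COc1ccc([Mg]Cl)c(O[Si](C)(C)C(C)(C)C)c1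
F3 | step 1 | 3-hydroxy-4-iodophenyl pivalate | CC(C)(C)C(=O)Oc1ccc(I)c(O)c1
F4 | step 1 | 3-(TBS-oxy)-4-iodophenyl pivalate | CC(C)(C)C(=O)Oc1ccc(I)c(O[Si](C)(C)C(C)(C)C)c1
F5 | step 1 | 3-(TBS-oxy)-4-iodophenol | Oc1ccc(I)c(O[Si](C)(C)C(C)(C)C)c1
F6 | step 4 | 5-(geranyloxy)-2-iodophenyl acetate | CC(C)=CCC/C(C)=C/COc1ccc(I)c(OC(C)=O)c1
F7 | step 4 | (2E)-1-[2-acetoxy-4-(geranyloxy)phenyl]-3-(4-acetoxyphenyl)prop-2-en-1-one | CC(C)=CCC/C(C)=C/COc1ccc(C(=O)/C=C/c2ccc(OC(C)=O)cc2)c(OC(C)=O)c1
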